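**Retrosynthetic overview**
- Feature: in the tetralin core, C1 (aryl-bearing CH) and C4 (CH2) of ring B are each bonded directly to ring A, at C8a and C4a. Ring A carries only H (C5, C8) and O (C6, C7).
- Key disconnection: ring A is cut into three alkynes (C8a≡C8, C4a≡C5, C6≡C7). This also opens ring B and leads to an open-chain 1,7-diyne holding the C1–C3 triad, plus bis(pinacolboryl)ethyne. The two C–B bonds become C–OMe at the end.
- Diyne: the C2 methyl comes from CH2OH and C4a≡C5 from a δ-lactone carbonyl. The C1–C2 bond comes from a syn-selective Nicholas alkylation of an Evans boron enolate, and C3 from desymmetrised 3-methylglutaric anhydride.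
- Ring order: no carbocycle exists before the key step. Ring B (C4a–C8a) and ring A (C5–C6, C7–C8) then close in one operation.

Key step: step 13

Assumption: tetralin numbering is used throughout (C1 aryl-bearing, C2 and C3 methyl-bearing, C4 = CH2), and the quinidine-derived catalyst of step 1 is taken to give the S half-ester; the quinine-derived pseudoenantiomer (DHQ)2AQN is used instead if the sense of induction proves opposite.

**Step 1**
Reactants: 1 3-methylglutaric anhydride
Product: 2 (3S)-5-methoxy-3-methyl-5-oxopentanoic acid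
Conditions: MeOH (10 equiv), (DHQD)2AQN (30 mol%), Et2O, −40 °C
Reagents that add atoms: methanol, SMILES CO
Why: Cinchona-alkaloid-catalysed methanolytic desymmetrisation of a prochiral glutaric anhydride, in which the quinuclidine nitrogen activates methanol as a general base inside the chiral pocket so that one enantiotopic carbonyl group is opened preferentially and the methyl-bearing carbon (future C3) is fixed.

**Step 2**
Reactants: 2 (3S)-5-methoxy-3-methyl-5-oxopentanoic acid; 3 (4S)-4-benzyl-1,3-oxazolidin-2-one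
Product: 5 methyl (3S)-5-[(4S)-4-benzyl-2-oxo-1,3-oxazolidin-3-yl]-3-methyl-5-oxopentanoate, via mixed pivalic anhydride 4 (not isolated)
Conditions: PivCl, Et3N, THF, −20 °C; then LiCl, 3, −20 °C → rt
Reagents that add atoms: none
Why: Mixed-anhydride N-acylation of an Evans oxazolidinone (LiCl/Et3N variant), in which the lithium-activated carbamate nitrogen attacks the unhindered acyl carbonyl of 4 rather than the pivaloyl one, the methyl ester and C3 stay untouched, and material from the minor enantiomer of 2 becomes a diastereomer that can be removed later by chromatography.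

**Step 3**
Reactants: 6 ethynyl(trimethyl)silane; 7 3,4-dimethoxybenzaldehyde
Product: 10 rac-1-(3,4-dimethoxyphenyl)-3-(trimethylsilyl)prop-2-yn-1-yl acetate, via lithium silylacetylide 8 (not isolated), via lithium propargylic alkoxide 9 (not isolated)
Conditions: n-BuLi, THF, −78 °C; 7, −78 → 0 °C; Ac2O, 0 °C → rt
Reagents that add atoms: acetic anhydride, SMILES CC(=O)OC(C)=O
Why: 1,2-addition of a lithium acetylide to an aromatic aldehyde followed by O-acetylation of the alkoxide in the same flask, the carbinol carbon being left racemic on purpose because it is ionised in step 5.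

**Step 4**
Reactants: 10 rac-1-(3,4-dimethoxyphenyl)-3-(trimethylsilyl)prop-2-yn-1-yl acetate
Product: 11 Co2(CO)6 complex of acetate 10 (racemic)
Conditions: Co2(CO)8 (1.05 equiv), CH2Cl2, rt
Reagents that add atoms: Co2(CO)8, SMILES O=C=[Co](=C=O)(=C=O)(=C=O)[Co](=C=O)(=C=O)(=C=O)=C=O
Why: Alkyne complexation by zerovalent cobalt carbonyl (first stage of the Nicholas reaction), a ligand exchange of two CO for the triple bond that tolerates acetate, silyl and aryl ether groups and creates no stereocentre of consequence.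

**Step 5**
Reactants: 5 methyl (3S)-5-[(4S)-4-benzyl-2-oxo-1,3-oxazolidin-3-yl]-3-methyl-5-oxopentanoate; 11 Co2(CO)6 complex of acetate 10
Product: 14 Co2(CO)6 complex of imide 15 (C1/C2 syn; configuration as in 15), via Z-dibutylboron enolate 12 (not isolated), via cluster-stabilised propargylic cation triflate 13 (not isolated)
Conditions: 5, Bu2BOTf (2.5 equiv), i-Pr2NEt (1.3 equiv), CH2Cl2, −78 → 0 °C; 11 (1.5 equiv), −78 → 0 °C; pH 7 buffer
Reagents that add atoms: none
Why: Nicholas reaction of an Evans boron enolate: surplus Bu2BOTf ionises 11 to the cluster- and aryl-stabilised cation 13, the boron-chelated Z-enolate 12 is attacked on the face opposite the benzyl group (sets C2 in the sense of an Evans alkylation), and an open transition state that holds the bulky silylalkyne–Co2(CO)6 cluster anti to the branched enolate substituent and turns the cation hydrogen toward the enolate oxygen terminus gives the syn C1/C2 relation, while fast racemisation of the fluxional cation lets both antipodes of 11 converge on one diastereomer.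

**Step 6**
Reactants: 14 Co2(CO)6 complex of imide 15
Product: 15 methyl (3R,4R,5S)-4-{[(4S)-4-benzyl-2-oxo-1,3-oxazolidin-3-yl]carbonyl}-5-(3,4-dimethoxyphenyl)-3-methyl-7-(trimethylsilyl)hept-6-ynoate
Conditions: Fe(NO3)3·9H2O (excess), EtOH, 0 °C → rt
Reagents that add atoms: none
Why: Oxidative decomplexation (last stage of the Nicholas sequence), in which trivalent iron oxidises the cluster to divalent cobalt with loss of CO and releases the silyl alkyne under mildly acidic conditions that leave imide, ester, aryl ethers and all three stereocentres untouched.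

**Step 7**
Reactants: 15 methyl (3R,4R,5S)-4-{[(4S)-4-benzyl-2-oxo-1,3-oxazolidin-3-yl]carbonyl}-5-(3,4-dimethoxyphenyl)-3-methyl-7-(trimethylsilyl)hept-6-ynoate
Product: 17 (4R,5R)-5-[(1S)-1-(3,4-dimethoxyphenyl)-3-(trimethylsilyl)prop-2-yn-1-yl]-4-methyloxan-2-one, via hydroxy ester 16 (not isolated)
Conditions: NaBH4, THF/H2O (4:1), 0 °C → rt; then TsOH (cat.), CH2Cl2, rt
Reagents that add atoms: none
Why: Reductive cleavage of the Evans auxiliary by borohydride at the more electrophilic exocyclic imide carbonyl, which a methyl ester survives, followed by acid-catalysed transesterification of 16 to the trans-4,5-disubstituted six-membered lactone, so that the future C2-methyl carbon (CH2–O) and the future C4a (C=O) are told apart without protecting groups.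

**Step 8**
Reactants: 17 (4R,5R)-5-[(1S)-1-(3,4-dimethoxyphenyl)-3-(trimethylsilyl)prop-2-yn-1-yl]-4-methyloxan-2-one
Product: 18 (4R,5R)-5-[(1S)-1-(3,4-dimethoxyphenyl)-3-(trimethylsilyl)prop-2-yn-1-yl]-4-methyloxan-2-ol (anomer mixture)
Conditions: i-Bu2AlH (1.1 equiv), CH2Cl2, −78 °C; aq. potassium sodium tartrate
Reagents that add atoms: none
Why: Partial lactone reduction, since the tetrahedral aluminium lactolate formed from one equivalent of i-Bu2AlH is stable at −78 °C and the silyl alkyne is not hydroaluminated at that temperature.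

**Step 9**
Reactants: 18 (4R,5R)-5-[(1S)-1-(3,4-dimethoxyphenyl)-3-(trimethylsilyl)prop-2-yn-1-yl]-4-methyloxan-2-ol
Product: 19 (2R,3R)-2-[(1R)-1-(3,4-dimethoxyphenyl)prop-2-yn-1-yl]-3-methylhex-5-yn-1-ol
Conditions: dimethyl (1-diazo-2-oxopropyl)phosphonate (2 equiv), K2CO3, MeOH, 0 °C → rt
Reagents that add atoms: dimethyl (1-diazo-2-oxopropyl)phosphonate, SMILES CC(=O)C(=[N+]=[N-])P(=O)(OC)OC
Why: Ohira–Bestmann variant of the Seyferth–Gilbert homologation acting on the open hydroxy-aldehyde tautomer of 18 (addition, cycloelimination, loss of N2 and 1,2-hydrogen shift of the alkylidene carbene), which adds C5 next to a non-stereogenic CH2, while the same K2CO3/MeOH protodesilylates the C1 alkyne and is too weak a base to isomerise the benzylic propargylic centre.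

**Step 10**
Reactants: 19 (2R,3R)-2-[(1R)-1-(3,4-dimethoxyphenyl)prop-2-yn-1-yl]-3-methylhex-5-yn-1-ol
Product: 20 (2R,3R)-2-[(1R)-1-(3,4-dimethoxyphenyl)prop-2-yn-1-yl]-3-methylhex-5-yn-1-yl 4-methylbenzenesulfonate
Conditions: TsCl, Et3N, DMAP (cat.), CH2Cl2, 0 °C → rt
Reagents that add atoms: 4-methylbenzenesulfonyl chloride, SMILES Cc1ccc(cc1)S(=O)(=O)Cl
Why: Sulfonylation of the only hydroxyl group under amine base with nucleophilic catalysis by DMAP, a reaction that touches neither alkyne nor any stereocentre.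

**Step 11**
Reactants: 20 (2R,3R)-2-[(1R)-1-(3,4-dimethoxyphenyl)prop-2-yn-1-yl]-3-methylhex-5-yn-1-yl 4-methylbenzenesulfonate
Product: 21 (3R,4R,5R)-3-(3,4-dimethoxyphenyl)-4,5-dimethylocta-1,7-diyne
Conditions: LiAlH4 (excess), THF, 0 °C → reflux
Reagents that add atoms: none
Why: SN2 displacement of a primary tosylate by hydride, the classical CH2OH-to-CH3 sequence of lignan chemistry, in which isolated terminal alkynes are at most deprotonated reversibly by LiAlH4 and the three stereocentres are not part of the reacting carbon.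

**Step 12**
Reactants: 22 trichloroethene; 23 2-isopropoxy-4,4,5,5-tetramethyl-1,3,2-dioxaborolane
Product: 26 1,2-bis(4,4,5,5-tetramethyl-1,3,2-dioxaborolan-2-yl)ethyne, via dilithioethyne 24 (not isolated), via dilithium bis-ate complex 25 (not isolated)
Conditions: n-BuLi (3 equiv), Et2O/THF, −78 °C → rt; 23 (2 equiv), −78 °C; HCl in Et2O (2 equiv), −78 °C → rt
Reagents that add atoms: none
Why: Elimination and chlorine–lithium exchange convert trichloroethene into dilithioethyne, which adds to two borate esters, and anhydrous HCl collapses the bis-ate complex 25 with loss of propan-2-ol, the standard alkynylboronate synthesis applied at both alkyne termini.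

**Step 13**
Reactants: 21 (3R,4R,5R)-3-(3,4-dimethoxyphenyl)-4,5-dimethylocta-1,7-diyne; 26 1,2-bis(4,4,5,5-tetramethyl-1,3,2-dioxaborolan-2-yl)ethyne
Product: 27 (1S,2R,3R)-1-(3,4-dimethoxyphenyl)-2,3-dimethyl-6,7-bis(4,4,5,5-tetramethyl-1,3,2-dioxaborolan-2-yl)-1,2,3,4-tetrahydronaphthalene (all-cis)
Conditions: CpCo(CO)2 (20 mol%), 26 (4 equiv), degassed xylenes, reflux, visible-light lamp; 21 added by syringe pump over 10 h
Reagents that add atoms: none
Why: CpCo(CO)2 loses CO under heat and light to give the CpCo fragment of monovalent cobalt, which binds both alkynes of 21 and couples them oxidatively to a cobaltacyclopentadiene of trivalent cobalt, forming C4a–C8a. The boryl alkyne 26 then coordinates and inserts (or adds in a [4+2] sense), and reductive elimination forms C5–C6 and C7–C8, releases the arene and returns CpCo. The closest known reaction type is the cobalt-mediated [2+2+2] co-cyclotrimerisation of α,ω-diynes with alkynylboronates or bis(trimethylsilyl)ethyne to fused benzenes. Ring B closes as a six-membered carbocycle in the oxidative coupling, because the four-atom C1–C4 tether forces the two internal alkyne carbons to join, and ring A closes in the insertion/reductive-elimination event with irreversible aromatisation. No stereocentre is made or broken, since C1, C2 and C3 are sp3 spectators under neutral conditions, so the triad set in the open chain is carried into the ring as the all-cis array. The step needs cross- rather than homo-cyclotrimerisation, which is secured by slow addition of 21 to a fourfold excess of 26, whose two bulky boryl groups hinder its own trimerisation, while the symmetry of 26 and the terminal alkynes of 21 remove any regiochemical question and leave H at C5 and C8.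

**Step 14**
Reactants: 27 (1S,2R,3R)-1-(3,4-dimethoxyphenyl)-2,3-dimethyl-6,7-bis(4,4,5,5-tetramethyl-1,3,2-dioxaborolan-2-yl)-1,2,3,4-tetrahydronaphthalene
Product: 28 (1S,2R,3R)-1-(3,4-dimethoxyphenyl)-2,3-dimethyl-1,2,3,4-tetrahydronaphthalene-6,7-diol
Conditions: NaBO3·4H2O (6 equiv), THF/H2O (1:1), rt, N2; aq. NH4Cl; used crude
Reagents that add atoms: sodium perborate, SMILES [Na+].[Na+].O[B-]1(O)OO[B-](O)(O)OO1
Why: Ipso-oxidation of aryl boronates by perborate (peroxide addition to boron, 1,2-aryl shift from boron to oxygen, hydrolysis), a mild reagent under which the catechol is held as its borate complex and so shielded from over-oxidation, the veratryl ring and the stereocentres being inert.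

**Step 15**
Reactants: 28 (1S,2R,3R)-1-(3,4-dimethoxyphenyl)-2,3-dimethyl-1,2,3,4-tetrahydronaphthalene-6,7-diol
Product: 29 (1S,2R,3R)-1-(3,4-dimethoxyphenyl)-6,7-dimethoxy-2,3-dimethyl-1,2,3,4-tetrahydronaphthalene (target)
Conditions: MeI (6 equiv), K2CO3, acetone, reflux, N2
Reagents that add atoms: iodomethane, SMILES CI
Why: Williamson O-methylation of both phenoxides with MeI under carbonate base and exclusion of air, which completes the 6,7-dimethoxy pattern and gives the target with the C1–C3 configuration unchanged.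

**Compound list**
1 | 3-methylglutaric anhydride | CC1CC(=O)OC(=O)C1 | starting material
2 | (3S)-5-methoxy-3-methyl-5-oxopentanoic acid | OC(=O)C[C@H](C)CC(=O)OC | intermediate
3 | (4S)-4-benzyl-1,3-oxazolidin-2-one | O=C1N[C@@H](Cc2ccccc2)CO1 | starting material
4 | mixed pivalic anhydride of 2 (stereocentre unchanged) | COC(=O)C[C@@H](C)CC(=O)OC(=O)C(C)(C)C | intermediate
5 | methyl (3S)-5-[(4S)-4-benzyl-2-oxo-1,3-oxazolidin-3-yl]-3-methyl-5-oxopentanoate | COC(=O)C[C@@H](C)CC(=O)N1[C@@H](Cc2ccccc2)COC1=O | intermediate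
6 | ethynyl(trimethyl)silane | C#C[Si](C)(C)C | starting material
7 | 3,4-dimethoxybenzaldehyde | COc1ccc(C=O)cc1OC | starting material
8 | lithium (trimethylsilyl)acetylide | [Li]C#C[Si](C)(C)C | intermediate
9 | lithium 1-(3,4-dimethoxyphenyl)-3-(trimethylsilyl)prop-2-yn-1-olate (racemic) | [Li]OC(C#C[Si](C)(C)C)c1ccc(OC)c(OC)c1 | intermediate
10 | rac-1-(3,4-dimethoxyphenyl)-3-(trimethylsilyl)prop-2-yn-1-yl acetate | CC(=O)OC(C#C[Si](C)(C)C)c1ccc(OC)c(OC)c1 | intermediate
11 | Co2(CO)6 complex of 10 (racemic, drawn as dicobaltatetrahedrane) | CC(=O)OC(c1ccc(OC)c(OC)c1)C12C3([Si](C)(C)C)[Co]1(=C=O)(=C=O)(=C=O)[Co]23(=C=O)(=C=O)=C=O | intermediate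
12 | Z-dibutylboron enolate of 5 | COC(=O)C[C@@H](C)/C=C(\OB(CCCC)CCCC)N1[C@@H](Cc2ccccc2)COC1=O | intermediate
13 | Co2(CO)6-stabilised 1-(3,4-dimethoxyphenyl)-3-(trimethylsilyl)propargylium triflate | COc1ccc([CH+]C23C4([Si](C)(C)C)[Co]2(=C=O)(=C=O)(=C=O)[Co]34(=C=O)(=C=O)=C=O)cc1OC.[O-]S(=O)(=O)C(F)(F)F | intermediate
14 | Co2(CO)6 complex of 15 (same configuration) | COc1ccc([C@@H](C23C4([Si](C)(C)C)[Co]2(=C=O)(=C=O)(=C=O)[Co]34(=C=O)(=C=O)=C=O)[C@H](C(=O)N2[C@@H](Cc3ccccc3)COC2=O)[C@H](C)CC(=O)OC)cc1OC | intermediate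
15 | methyl (3R,4R,5S)-4-{[(4S)-4-benzyl-2-oxo-1,3-oxazolidin-3-yl]carbonyl}-5-(3,4-dimethoxyphenyl)-3-methyl-7-(trimethylsilyl)hept-6-ynoate | COc1ccc([C@@H](C#C[Si](C)(C)C)[C@H](C(=O)N2[C@@H](Cc3ccccc3)COC2=O)[C@H](C)CC(=O)OC)cc1OC | intermediate
16 | methyl (3R,4R,5S)-5-(3,4-dimethoxyphenyl)-4-(hydroxymethyl)-3-methyl-7-(trimethylsilyl)hept-6-ynoate | COc1ccc([C@@H](C#C[Si](C)(C)C)[C@H](CO)[C@H](C)CC(=O)OC)cc1OC | intermediate
17 | (4R,5R)-5-[(1S)-1-(3,4-dimethoxyphenyl)-3-(trimethylsilyl)prop-2-yn-1-yl]-4-methyloxan-2-one (trans lactone) | COc1ccc([C@@H](C#C[Si](C)(C)C)[C@@H]2COC(=O)C[C@H]2C)cc1OC | intermediate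
18 | (4R,5R)-5-[(1S)-1-(3,4-dimethoxyphenyl)-3-(trimethylsilyl)prop-2-yn-1-yl]-4-methyloxan-2-ol (anomer mixture) | COc1ccc([C@@H](C#C[Si](C)(C)C)[C@@H]2COC(O)C[C@H]2C)cc1OC | intermediate
19 | (2R,3R)-2-[(1R)-1-(3,4-dimethoxyphenyl)prop-2-yn-1-yl]-3-methylhex-5-yn-1-ol | COc1ccc([C@@H](C#C)[C@H](CO)[C@H](C)CC#C)cc1OC | intermediate
20 | (2R,3R)-2-[(1R)-1-(3,4-dimethoxyphenyl)prop-2-yn-1-yl]-3-methylhex-5-yn-1-yl 4-methylbenzenesulfonate | COc1ccc([C@@H](C#C)[C@H](COS(=O)(=O)c2ccc(C)cc2)[C@H](C)CC#C)cc1OC | intermediate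
21 | (3R,4R,5R)-3-(3,4-dimethoxyphenyl)-4,5-dimethylocta-1,7-diyne | COc1ccc([C@@H](C#C)[C@H](C)[C@H](C)CC#C)cc1OC | intermediate
22 | trichloroethene | ClC=C(Cl)Cl | starting material
23 | 2-isopropoxy-4,4,5,5-tetramethyl-1,3,2-dioxaborolane | CC(C)OB1OC(C)(C)C(C)(C)O1 | starting material
24 | dilithioethyne | [Li]C#C[Li] | intermediate
25 | dilithium ethyne-1,2-diylbis[isopropoxy(pinacolato)borate] | [Li+].[Li+].CC(C)O[B-]1(OC(C)(C)C(C)(C)O1)C#C[B-]1(OC(C)C)OC(C)(C)C(C)(C)O1 | intermediate
26 | 1,2-bis(4,4,5,5-tetramethyl-1,3,2-dioxaborolan-2-yl)ethyne | CC1(C)OB(C#CB2OC(C)(C)C(C)(C)O2)OC1(C)C | intermediate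
27 | (1S,2R,3R)-1-(3,4-dimethoxyphenyl)-2,3-dimethyl-6,7-bis(pinacolboryl)-1,2,3,4-tetrahydronaphthalene (all-cis) | COc1ccc([C@H]2c3cc(B4OC(C)(C)C(C)(C)O4)c(B4OC(C)(C)C(C)(C)O4)cc3C[C@@H](C)[C@H]2C)cc1OC | intermediate
28 | (1S,2R,3R)-1-(3,4-dimethoxyphenyl)-2,3-dimethyl-1,2,3,4-tetrahydronaphthalene-6,7-diol | COc1ccc([C@H]2c3cc(O)c(O)cc3C[C@@H](C)[C@H]2C)cc1OC | intermediate
29 | (1S,2R,3R)-1-(3,4-dimethoxyphenyl)-6,7-dimethoxy-2,3-dimethyl-1,2,3,4-tetrahydronaphthalene | COc1ccc([C@H]2c3cc(OC)c(OC)cc3C[C@@H](C)[C@H]2C)cc1OC | target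

**Step count**
Total step count: 15. Longest linear sequence: 12 steps (1, 2, 5, 6, 7, 8, 9, 10, 11, 13, 14, 15; the branch 3, 4, 5 … 15 has the same length).

**Steps most likely to fail**

Step 13. The diyne may oligomerise, or be trapped as an inert cobalt complex, faster than the crowded diboryl alkyne enters the cobaltacycle. The fallback sets out from 21 and comes back at 28.
- 21 is co-cyclised under the same CpCo(CO)2 slow-addition protocol with the slimmer, commercial 2-ethynyl-4,4,5,5-tetramethyl-1,3,2-dioxaborolane. This should give the regioisomeric 7-boryl tetralin F1 and 6-boryl tetralin F2.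
- The mixture is oxidised with NaBO3·4H2O to the 7-hydroxy tetralin F3 and the 6-hydroxy tetralin F4.
- IBX in DMF oxygenates each phenol at its less hindered free ortho position (C6 or C7 rather than C8 or C5), so both isomers converge on the 6,7-ortho-quinone F5.
- Na2S2O4 reduces F5 to catechol 28.
- The second oxygen thus comes from phenol ortho-oxidation, and the regiochemistry of the cycloaddition becomes irrelevant.

Step 5. Bond formation between two branched carbons may be slow, and the syn preference at C1 may erode with an aryl-substituted cluster cation. The fallback sets out from 2 and 7 and comes back at 19.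
- BH3·SMe2 reduces the acid of 2 to methyl (3S)-5-hydroxy-3-methylpentanoate F6, and Dess–Martin periodinane gives methyl (3S)-3-methyl-5-oxopentanoate F7.
- 7 with HC≡CMgBr and then Ac2O gives rac-1-(3,4-dimethoxyphenyl)prop-2-yn-1-yl acetate F8.
- F7 and F8 are joined by cooperative enamine/copper-allenylidene propargylic alkylation (CuOTf·0.5C6H6, Ph-pybox, (S)-α,α-diphenylprolinol trimethylsilyl ether, i-Pr2NEt, THF). A slim linear electrophile replaces the bulky cluster, the amine controls C2, and the ligand antipode is chosen to reinforce syn at C1. This gives the formyl ester F9.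
- NaBH4 gives the hydroxy ester F10, which lactonises to the terminal-alkyne lactone F11, and i-Bu2AlH gives the lactol F12.
- The conditions of step 9 convert F12 into 19.

Step 7. Hydride may attack the ring carbonyl of the oxazolidinone (endocyclic cleavage), because the exocyclic carbonyl sits between two branched carbons. The fallback sets out from 15 and comes back at 17.
- The small, soft nucleophile LiSEt (EtSH, n-BuLi, THF, 0 °C) displaces the auxiliary to give the S-ethyl thioester F13.
- NaBH4 in EtOH/THF reduces F13 selectively beside the methyl ester to hydroxy ester 16.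
- 16 closes to lactone 17 under TsOH catalysis.

**Further compounds**
F1 | step 13 | (1S,2R,3R)-1-(3,4-dimethoxyphenyl)-2,3-dimethyl-7-(pinacolboryl)-1,2,3,4-tetrahydronaphthalene | COc1ccc([C@H]2c3cc(B4OC(C)(C)C(C)(C)O4)ccc3C[C@@H](C)[C@H]2C)cc1OC
F2 | step 13 | (1S,2R,3R)-1-(3,4-dimethoxyphenyl)-2,3-dimethyl-6-(pinacolboryl)-1,2,3,4-tetrahydronaphthalene | COc1ccc([C@H]2c3ccc(B4OC(C)(C)C(C)(C)O4)cc3C[C@@H](C)[C@H]2C)cc1OC
F3 | step 13 | (1S,2R,3R)-1-(3,4-dimethoxyphenyl)-2,3-dimethyl-1,2,3,4-tetrahydronaphthalen-7-ol | COc1ccc([C@H]2c3cc(O)ccc3C[C@@H](C)[C@H]2C)cc1OC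
F4 | step 13 | (1S,2R,3R)-1-(3,4-dimethoxyphenyl)-2,3-dimethyl-1,2,3,4-tetrahydronaphthalen-6-ol | COc1ccc([C@H]2c3ccc(O)cc3C[C@@H](C)[C@H]2C)cc1OC
F5 | step 13 | (1S,2R,3R)-1-(3,4-dimethoxyphenyl)-2,3-dimethyl-1,2,3,4-tetrahydronaphthalene-6,7-dione | COc1ccc([C@H]2C3=CC(=O)C(=O)C=C3C[C@@H](C)[C@H]2C)cc1OC
F6 | step 5 | methyl (3S)-5-hydroxy-3-methylpentanoate | COC(=O)C[C@@H](C)CCO
F7 | step 5 | methyl (3S)-3-methyl-5-oxopentanoate | COC(=O)C[C@@H](C)CC=O
F8 | step 5 | rac-1-(3,4-dimethoxyphenyl)prop-2-yn-1-yl acetate | CC(=O)OC(C#C)c1ccc(OC)c(OC)c1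
F9 | step 5 | methyl (3R,4R,5R)-5-(3,4-dimethoxyphenyl)-4-formyl-3-methylhept-6-ynoate | COc1ccc([C@@H](C#C)[C@H](C=O)[C@H](C)CC(=O)OC)cc1OC
F10 | step 5 | methyl (3R,4R,5R)-5-(3,4-dimethoxyphenyl)-4-(hydroxymethyl)-3-methylhept-6-ynoate | COc1ccc([C@@H](C#C)[C@H](CO)[C@H](C)CC(=O)OC)cc1OC
F11 | step 5 | (4R,5R)-5-[(1R)-1-(3,4-dimethoxyphenyl)prop-2-yn-1-yl]-4-methyloxan-2-one | COc1ccc([C@@H](C#C)[C@@H]2COC(=O)C[C@H]2C)cc1OC
F12 | step 5 | (4R,5R)-5-[(1R)-1-(3,4-dimethoxyphenyl)prop-2-yn-1-yl]-4-methyloxan-2-ol (anomer mixture) | COc1ccc([C@@H](C#C)[C@@H]2COC(O)C[C@H]2C)cc1OC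
F13 | step 7 | methyl (3R,4R,5S)-5-(3,4-dimethoxyphenyl)-4-[(ethylsulfanyl)carbonyl]-3-methyl-7-(trimethylsilyl)hept-6-ynoate | COc1ccc([C@@H](C#C[Si](C)(C)C)[C@H](C(=O)SCC)[C@H](C)CC(=O)OC)cc1OC
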